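**Plan**
- Cuts: first the lactone acyl–oxygen bond between the ring-A carbonyl and O-5 of the chromene unit. Then the two ring-A C–C bonds C(prenyl)–C(OAr) and C(OH)–C(CO2R). Last the alkynyl C–O and C–CO2 bonds and the pyran ring.
- Enabling feature: the six ring-A carbons carry OH, prenyl, OH, prenyl, O-aryl and C=O in strict O/C alternation. Four of them form a 1,3-dioxygenated 2,4-diprenylbutadiene. The other two form an alkyne bearing the ring-B aryloxy group and an ester.
- Forward order: ring B is bought as 2,5-dibromohydroquinone. The pyran ring is fused on by a propargyl-ether Claisen cyclization. The second bromine becomes the phenol, which is converted into the aryloxypropiolate.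
- Ring A is then built on that alkyne by [4+2] cycloaddition and aromatization, with the diaryl ether already in place. The seven-membered lactone closes last.
- Stereochemistry: the target has no stereocentre, so none has to be set.

Key step: step 12

Remark: the alkene geometries written for 8 and 22 are the expected ones. They are erased in steps 12 and 11, so isomer mixtures are acceptable.

Remark: the alkyne ester is allyl. A benzoate flanked by two ortho oxygen substituents resists saponification, and an aryl lactone lies uphill from a methyl ester. The carboxyl group is therefore freed under neutral conditions and closed with a dehydrating agent.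

Remark: ring B of 30 and 31 is a free hydroquinone, so steps 13–15 are run in degassed solvents under argon.

**Step 1**
Reactants: 1 methyl acetoacetate; 2 prenyl bromide
Product: 4 methyl 7-methyl-3-oxooct-6-enoate, via acetoacetate dianion 3 (not isolated)
Conditions: NaH, THF, 0 °C; n-BuLi, 0 °C; 2 (1.0 equiv), 0 °C → rt; aq HCl
Reagents that add atoms: none
Why: In this γ-alkylation of an acetoacetate dianion the more basic terminal carbanion reacts first, so the allylic bromide should enter only at the methyl carbon by SN2.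

**Step 2**
Reactants: 4 methyl 7-methyl-3-oxooct-6-enoate; 2 prenyl bromide
Product: 5 methyl 7-methyl-2-(3-methylbut-2-en-1-yl)-3-oxooct-6-enoate (racemic)
Conditions: K2CO3, acetone, reflux
Reagents that add atoms: none
Why: This is a classical acetoacetic ester α-alkylation in which the soft stabilized enolate is C-alkylated by the allylic bromide, and one equivalent of 2 limits double alkylation.

**Step 3**
Reactants: 5 methyl 7-methyl-2-(3-methylbut-2-en-1-yl)-3-oxooct-6-enoate
Product: 6 methyl 7-methyl-2-(3-methylbut-2-en-1-yl)-3-(trimethylsilyloxy)octa-2,6-dienoate (E/Z mixture)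
Conditions: TMSCl, Et3N, toluene, rt
Reagents that add atoms: chlorotrimethylsilane C[Si](C)(C)Cl
Why: O-silylation of the enolizable β-keto ester is the first half of the standard two-stage preparation of 1-alkoxy-1,3-bis(silyloxy)dienes, and 2-alkyl substrates are known to take part.

**Step 4**
Reactants: 6 methyl 7-methyl-2-(3-methylbut-2-en-1-yl)-3-(trimethylsilyloxy)octa-2,6-dienoate
Product: 8 (1Z,3Z)-1-methoxy-2,4-bis(3-methylbut-2-en-1-yl)-1,3-bis(trimethylsilyloxy)buta-1,3-diene, via lithium dienolate 7 (not isolated)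
Conditions: LDA, THF, −78 °C; TMSCl, −78 °C → rt; salts filtered off in hexane, used crude
Reagents that add atoms: chlorotrimethylsilane C[Si](C)(C)Cl
Why: Kinetic γ-deprotonation of the β-silyloxy enoate gives the extended dienolate, which the hard silyl chloride traps on the ester oxygen in the second half of the standard diene preparation.

**Step 5**
Reactants: 9 2,5-dibromohydroquinone
Product: 10 1,4-dibromo-2,5-bis(methoxymethoxy)benzene
Conditions: MOMCl, i-Pr2NEt, CH2Cl2, 0 °C → rt
Reagents that add atoms: chloromethyl methyl ether COCCl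
Why: This Williamson-type acetal ether formation on both phenols gives groups that tolerate organolithiums, carbonate bases and heat.

**Step 6**
Reactants: 10 1,4-dibromo-2,5-bis(methoxymethoxy)benzene
Product: 13 4-bromo-2,5-bis(methoxymethoxy)phenol, via aryllithium 11 (not isolated), via lithium aryltrimethoxyborate 12 (not isolated)
Conditions: n-BuLi (1.0 equiv), THF, −78 °C; B(OMe)3, −78 °C → rt; H2O2, aq NaOH, 0 °C
Reagents that add atoms: hydrogen peroxide OO
Why: A single bromine–lithium exchange on the symmetric dibromide is followed by borylation and oxidative 1,2-aryl shift, and either bromine gives the same phenol.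

**Step 7**
Reactants: 13 4-bromo-2,5-bis(methoxymethoxy)phenol; 14 3-chloro-3-methylbut-1-yne
Product: 15 1-bromo-2,5-bis(methoxymethoxy)-4-[(2-methylbut-3-yn-2-yl)oxy]benzene
Conditions: K2CO3, KI (cat.), CuI (cat.), DMF, 60 °C, N2
Reagents that add atoms: none
Why: Copper-assisted O-alkylation of a phenoxide with the tertiary propargylic chloride is the usual entry to 1,1-dimethylpropargyl aryl ethers.

**Step 8**
Reactants: 15 1-bromo-2,5-bis(methoxymethoxy)-4-[(2-methylbut-3-yn-2-yl)oxy]benzene
Product: 17 6-bromo-5,8-bis(methoxymethoxy)-2,2-dimethyl-2H-chromene, via o-allenylphenol 16 (not isolated)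
Conditions: o-xylene, 140 °C
Reagents that add atoms: none
Why: The aromatic propargyl Claisen rearrangement is followed by a 1,5-hydrogen shift and oxa-6π electrocyclization, and only one ortho position carries hydrogen, so a single chromene should form.

**Step 9**
Reactants: 17 6-bromo-5,8-bis(methoxymethoxy)-2,2-dimethyl-2H-chromene
Product: 20 5,8-bis(methoxymethoxy)-2,2-dimethyl-2H-chromen-6-ol, via chromenyllithium 18 (not isolated), via lithium chromenyltrimethoxyborate 19 (not isolated)
Conditions: n-BuLi, THF, −78 °C; B(OMe)3, −78 °C → rt; H2O2, aq NaOH, 0 °C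
Reagents that add atoms: hydrogen peroxide OO
Why: Bromine–lithium exchange, borylation and oxidation place the oxygen exactly where the bromine stood, and basic peroxide leaves the unactivated chromene alkene alone.

**Step 10**
Reactants: 20 5,8-bis(methoxymethoxy)-2,2-dimethyl-2H-chromen-6-ol; 21 trichloroethylene
Product: 22 6-{[(E)-1,2-dichlorovinyl]oxy}-5,8-bis(methoxymethoxy)-2,2-dimethyl-2H-chromene
Conditions: K2CO3, DMF, 70 °C
Reagents that add atoms: none
Why: In this known dichlorovinyl ether synthesis the base eliminates HCl from 21, and the phenoxide adds anti to the resulting chloroalkyne to fix the E geometry.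

**Step 11**
Reactants: 22 6-{[(E)-1,2-dichlorovinyl]oxy}-5,8-bis(methoxymethoxy)-2,2-dimethyl-2H-chromene; 23 allyl chloroformate
Product: 26 allyl 3-{[5,8-bis(methoxymethoxy)-2,2-dimethyl-2H-chromen-6-yl]oxy}propiolate, via chloroethynyl ether 24 (not isolated), via lithium aryloxyacetylide 25 (not isolated)
Conditions: n-BuLi (2.2 equiv), THF, −78 → −40 °C; cannulated into 23 (excess), THF, −78 °C; Et3N-deactivated silica
Reagents that add atoms: none
Why: β-Elimination followed by chlorine–lithium exchange is the established route from aryl dichlorovinyl ethers to lithium aryloxyacetylides, and acyl substitution on a chloroformate under inverse addition should stop at the ynoate.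

**Step 12**
Reactants: 8 (1Z,3Z)-1-methoxy-2,4-bis(3-methylbut-2-en-1-yl)-1,3-bis(trimethylsilyloxy)buta-1,3-diene; 26 allyl 3-{[5,8-bis(methoxymethoxy)-2,2-dimethyl-2H-chromen-6-yl]oxy}propiolate
Product: 29 allyl 2-{[5,8-bis(methoxymethoxy)-2,2-dimethyl-2H-chromen-6-yl]oxy}-4,6-dihydroxy-3,5-bis(3-methylbut-2-en-1-yl)benzoate, via cyclohexadiene cycloadduct 27 (not isolated), via 4-O-trimethylsilyl ether 28 (not isolated)
Conditions: 8 (3 equiv), o-xylene (2 M), BHT (cat.), sealed tube, 130 °C, Ar; then 10% aq citric acid, THF, rt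
Reagents that add atoms: none
Why: Proposed new method: C4 of the electron-rich diene 8 should bond to the aryloxy-bearing alkyne carbon of 26 and the ketene-acetal carbon C1 to the ester-bearing carbon, either in one highly asynchronous [4+2] event or as a Mukaiyama–Michael addition followed by closure of the allenoate carbon onto the oxocarbenium carbon, giving 27; its mixed methyl silyl ketal then expels MeOSiMe3, the resulting dienone still holds a ring hydrogen at the prenyl-bearing sp3 carbon and tautomerizes to arene 28, and the last silyl ether falls off in the citric acid wash. The closest known reaction type is the thermal Diels–Alder/aromatization of 1-alkoxy-1,3-bis(silyloxy)dienes with 3-alkylpropiolates and macrocyclic ynoates, which gives 6-alkyl-2,4-dihydroxybenzoates; a 3-aryloxypropiolate has not been used as the two-carbon partner. Ring A closes as a six-membered carbocycle by intermolecular [4+2] cycloaddition, and both new C–C bonds arise in this operation. The two sp3 ring carbons of 27 vanish on aromatization, so no stereocentre needs control. One regiochemistry is required, and the ester acceptor and aryloxy donor polarize the triple bond in the same sense, so the oxygen-bearing carbon is its only electrophilic site and meets the most nucleophilic diene terminus, which places the new hydroxyl next to the ester. Chemoselectivity rests on the absence of acid: the prenyl, allyl and chromene alkenes are unactivated toward the diene and the MOM ethers tolerate heat, while the raised LUMO of the donor-substituted alkyne is offset by excess diene, high concentration and temperature.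

**Step 13**
Reactants: 29 allyl 2-{[5,8-bis(methoxymethoxy)-2,2-dimethyl-2H-chromen-6-yl]oxy}-4,6-dihydroxy-3,5-bis(3-methylbut-2-en-1-yl)benzoate
Product: 30 allyl 2-[(5,8-dihydroxy-2,2-dimethyl-2H-chromen-6-yl)oxy]-4,6-dihydroxy-3,5-bis(3-methylbut-2-en-1-yl)benzoate
Conditions: aq HCl (3 M, cat.), MeOH–THF, 40 °C, Ar
Reagents that add atoms: none
Why: Acid-catalysed acetal exchange with methanol is the usual way to remove aryl MOM ethers from prenylated phenols, and the doubly ortho-substituted allyl ester is too hindered to transesterify.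

**Step 14**
Reactants: 30 allyl 2-[(5,8-dihydroxy-2,2-dimethyl-2H-chromen-6-yl)oxy]-4,6-dihydroxy-3,5-bis(3-methylbut-2-en-1-yl)benzoate
Product: 31 2-[(5,8-dihydroxy-2,2-dimethyl-2H-chromen-6-yl)oxy]-4,6-dihydroxy-3,5-bis(3-methylbut-2-en-1-yl)benzoic acid
Conditions: Pd(PPh3)4 (5 mol %), morpholine, THF, rt, Ar; cold pH 4 buffer
Reagents that add atoms: none
Why: In this Tsuji–Trost deallylation zerovalent palladium ionizes only the allyl ester and morpholine captures the allyl unit, so the decarboxylation-prone acid is released without acid, base or heat.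

**Step 15**
Reactants: 31 2-[(5,8-dihydroxy-2,2-dimethyl-2H-chromen-6-yl)oxy]-4,6-dihydroxy-3,5-bis(3-methylbut-2-en-1-yl)benzoic acid
Product: 32 garcinisidone E
Conditions: DCC, DMAP (cat.), CH2Cl2 (2 mM), 0 °C → rt, Ar
Reagents that add atoms: none
Why: Carbodiimide (Steglich-type) lactonization is the classical closure of 2-(2-hydroxyaryloxy)benzoic acids to depsidones, and only the ring-B hydroxyl next to the ether oxygen can reach the activated carboxyl, closing the seven-membered ring while dilution suppresses intermolecular esters.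

**Compound list**
1 | methyl acetoacetate | COC(=O)CC(C)=O | starting material
2 | prenyl bromide (1-bromo-3-methylbut-2-ene) | CC(C)=CCBr | starting material
3 | sodium lithium dianion of methyl acetoacetate | COC(=O)[CH-]C(=O)[CH2-].[Na+].[Li+] | intermediate
4 | methyl 7-methyl-3-oxooct-6-enoate | COC(=O)CC(=O)CCC=C(C)C | intermediate
5 | methyl 7-methyl-2-(3-methylbut-2-en-1-yl)-3-oxooct-6-enoate (racemic, labile α-carbon) | COC(=O)C(CC=C(C)C)C(=O)CCC=C(C)C | intermediate
6 | methyl 7-methyl-2-(3-methylbut-2-en-1-yl)-3-(trimethylsilyloxy)octa-2,6-dienoate (E/Z mixture at C2=C3) | COC(=O)C(CC=C(C)C)=C(CCC=C(C)C)O[Si](C)(C)C | intermediate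
7 | lithium dienolate of 6 | [Li+].COC([O-])=C(CC=C(C)C)C(O[Si](C)(C)C)=CCC=C(C)C | intermediate
8 | (1Z,3Z)-1-methoxy-2,4-bis(3-methylbut-2-en-1-yl)-1,3-bis(trimethylsilyloxy)buta-1,3-diene | CO/C(O[Si](C)(C)C)=C(CC=C(C)C)/C(O[Si](C)(C)C)=C/CC=C(C)C | intermediate
9 | 2,5-dibromohydroquinone | Oc1cc(Br)c(O)cc1Br | starting material
10 | 1,4-dibromo-2,5-bis(methoxymethoxy)benzene | COCOc1cc(Br)c(OCOC)cc1Br | intermediate
11 | 4-bromo-2,5-bis(methoxymethoxy)phenyllithium | [Li]c1cc(OCOC)c(Br)cc1OCOC | intermediate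
12 | lithium [4-bromo-2,5-bis(methoxymethoxy)phenyl]trimethoxyborate | [Li+].CO[B-](OC)(OC)c1cc(OCOC)c(Br)cc1OCOC | intermediate
13 | 4-bromo-2,5-bis(methoxymethoxy)phenol | COCOc1cc(Br)c(OCOC)cc1O | intermediate
14 | 3-chloro-3-methylbut-1-yne | C#CC(C)(C)Cl | starting material
15 | 1-bromo-2,5-bis(methoxymethoxy)-4-[(2-methylbut-3-yn-2-yl)oxy]benzene | C#CC(C)(C)Oc1cc(OCOC)c(Br)cc1OCOC | intermediate
16 | 4-bromo-3,6-bis(methoxymethoxy)-2-(3-methylbuta-1,2-dien-1-yl)phenol | CC(C)=C=Cc1c(O)c(OCOC)cc(Br)c1OCOC | intermediate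
17 | 6-bromo-5,8-bis(methoxymethoxy)-2,2-dimethyl-2H-chromene | Brc1cc(OCOC)c2OC(C)(C)C=Cc2c1OCOC | intermediate
18 | [5,8-bis(methoxymethoxy)-2,2-dimethyl-2H-chromen-6-yl]lithium | [Li]c1cc(OCOC)c2OC(C)(C)C=Cc2c1OCOC | intermediate
19 | lithium [5,8-bis(methoxymethoxy)-2,2-dimethyl-2H-chromen-6-yl]trimethoxyborate | [Li+].CO[B-](OC)(OC)c1cc(OCOC)c2OC(C)(C)C=Cc2c1OCOC | intermediate
20 | 5,8-bis(methoxymethoxy)-2,2-dimethyl-2H-chromen-6-ol | Oc1cc(OCOC)c2OC(C)(C)C=Cc2c1OCOC | intermediate
21 | trichloroethylene | ClC=C(Cl)Cl | starting material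
22 | 6-{[(E)-1,2-dichlorovinyl]oxy}-5,8-bis(methoxymethoxy)-2,2-dimethyl-2H-chromene | Cl/C=C(/Cl)Oc1cc(OCOC)c2OC(C)(C)C=Cc2c1OCOC | intermediate
23 | allyl chloroformate | C=CCOC(=O)Cl | starting material
24 | 6-(chloroethynyloxy)-5,8-bis(methoxymethoxy)-2,2-dimethyl-2H-chromene | ClC#COc1cc(OCOC)c2OC(C)(C)C=Cc2c1OCOC | intermediate
25 | lithium {[5,8-bis(methoxymethoxy)-2,2-dimethyl-2H-chromen-6-yl]oxy}acetylide | [Li]C#COc1cc(OCOC)c2OC(C)(C)C=Cc2c1OCOC | intermediate
26 | allyl 3-{[5,8-bis(methoxymethoxy)-2,2-dimethyl-2H-chromen-6-yl]oxy}propiolate | C=CCOC(=O)C#COc1cc(OCOC)c2OC(C)(C)C=Cc2c1OCOC | intermediate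
27 | allyl 2-(chromen-6-yloxy)-6-methoxy-3,5-diprenyl-4,6-bis(trimethylsilyloxy)cyclohexa-1,4-diene-1-carboxylate (diastereomer mixture, both centres transient) | COC1(O[Si](C)(C)C)C(CC=C(C)C)=C(O[Si](C)(C)C)C(CC=C(C)C)C(Oc2cc(OCOC)c3OC(C)(C)C=Cc3c2OCOC)=C1C(=O)OCC=C | intermediate
28 | allyl 2-{[5,8-bis(methoxymethoxy)-2,2-dimethyl-2H-chromen-6-yl]oxy}-6-hydroxy-3,5-diprenyl-4-(trimethylsilyloxy)benzoate | C=CCOC(=O)c1c(O)c(CC=C(C)C)c(O[Si](C)(C)C)c(CC=C(C)C)c1Oc1cc(OCOC)c2OC(C)(C)C=Cc2c1OCOC | intermediate
29 | allyl 2-{[5,8-bis(methoxymethoxy)-2,2-dimethyl-2H-chromen-6-yl]oxy}-4,6-dihydroxy-3,5-bis(3-methylbut-2-en-1-yl)benzoate | C=CCOC(=O)c1c(O)c(CC=C(C)C)c(O)c(CC=C(C)C)c1Oc1cc(OCOC)c2OC(C)(C)C=Cc2c1OCOC | intermediate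
30 | allyl 2-[(5,8-dihydroxy-2,2-dimethyl-2H-chromen-6-yl)oxy]-4,6-dihydroxy-3,5-bis(3-methylbut-2-en-1-yl)benzoate | C=CCOC(=O)c1c(O)c(CC=C(C)C)c(O)c(CC=C(C)C)c1Oc1cc(O)c2OC(C)(C)C=Cc2c1O | intermediate
31 | 2-[(5,8-dihydroxy-2,2-dimethyl-2H-chromen-6-yl)oxy]-4,6-dihydroxy-3,5-bis(3-methylbut-2-en-1-yl)benzoic acid | OC(=O)c1c(O)c(CC=C(C)C)c(O)c(CC=C(C)C)c1Oc1cc(O)c2OC(C)(C)C=Cc2c1O | intermediate
32 | garcinisidone E | CC(C)=CCc1c(O)c(CC=C(C)C)c2c(c1O)C(=O)Oc1c(cc(O)c3c1C=CC(C)(C)O3)O2 | target

**Step count**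
Total steps: 15. Longest linear sequence: 11 steps (steps 5–15, from 9). The diene branch (steps 1–4) joins at step 12.

**Steps most likely to fail**

**1. Step 12.**
- What may go wrong: the cycloaddition may be too slow because the aryloxy donor raises the alkyne LUMO. The ketene-acetal double bond may add in a [2+2] sense. The diene may lose silyl groups, or the ynoate may polymerize on long heating.
- Fallback: ring A would then be taken from an existing arene and the diaryl ether made by Chan–Lam coupling, setting out from bromide 17.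
- Bromine–lithium exchange, B(Oi-Pr)3 and mild hydrolysis give [5,8-bis(methoxymethoxy)-2,2-dimethyl-2H-chromen-6-yl]boronic acid F1.
- Commercial 2,4,6-trihydroxybenzoic acid is esterified (allyl bromide, KHCO3, DMF) to allyl 2,4,6-trihydroxybenzoate F2.
- Two silylations (TBSCl, imidazole) leave the hydrogen-bonded hydroxyl free and give allyl 2-hydroxy-4,6-bis(tert-butyldimethylsilyloxy)benzoate F3.
- Cu(OAc)2, pyridine and 4 Å sieves in CH2Cl2 under air join F1 and F3 to allyl 2-{[5,8-bis(methoxymethoxy)-2,2-dimethyl-2H-chromen-6-yl]oxy}-4,6-bis(tert-butyldimethylsilyloxy)benzoate F4.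
- TBAF buffered with AcOH frees allyl 2-{[5,8-bis(methoxymethoxy)-2,2-dimethyl-2H-chromen-6-yl]oxy}-4,6-dihydroxybenzoate F5.
- Double C-prenylation with 2 (NaH, toluene) fills the two open ring-A positions, both ortho to a phenoxide oxygen. The route is rejoined at 29.

**2. Step 11.**
- What may go wrong: ring lithiation next to a MOM ether may compete with acetylide formation. A second acetylide may add to the newly formed ester. The push–pull alkyne may hydrate during isolation.
- Fallback: the alkynyl C–O bond would be made without organolithiums, setting out from phenol 20.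
- Allyl propiolate is brominated (NBS, AgNO3 cat., acetone) to allyl 3-bromopropiolate F6.
- Phenol 20 adds to F6 in an oxa-Michael reaction (K2CO3, MeCN, 0 °C) to give allyl 3-bromo-3-{[5,8-bis(methoxymethoxy)-2,2-dimethyl-2H-chromen-6-yl]oxy}acrylate F7 (E/Z mixture).
- Dehydrobromination with KOt-Bu in THF at −78 °C is the closing move of the bromo-enol-ether route to aryl ynol ethers. It returns to the route at 26.

**3. Step 13.**
- What may go wrong: a ring-A hydroxyl may close onto a protonated prenyl group. Methanol may add to the chromene double bond. The liberated hydroquinone may oxidize in air.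
- Fallback: the ring-A phenols would be masked before any acid is applied, setting out from 29.
- TBSOTf and 2,6-lutidine give allyl 2-{[5,8-bis(methoxymethoxy)-2,2-dimethyl-2H-chromen-6-yl]oxy}-4,6-bis(tert-butyldimethylsilyloxy)-3,5-diprenylbenzoate F8.
- Acidic methanol then removes only the MOM groups and gives allyl 2-[(5,8-dihydroxy-2,2-dimethyl-2H-chromen-6-yl)oxy]-4,6-bis(tert-butyldimethylsilyloxy)-3,5-diprenylbenzoate F9.
- Pd(PPh3)4 with morpholine gives 2-[(5,8-dihydroxy-2,2-dimethyl-2H-chromen-6-yl)oxy]-4,6-bis(tert-butyldimethylsilyloxy)-3,5-diprenylbenzoic acid F10.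
- DCC closes F10 to garcinisidone E bis(tert-butyldimethylsilyl) ether F11.
- TBAF buffered with AcOH at 0 °C removes the silyl groups without opening the lactone. The route is rejoined at 32.

**Further compounds**
F1 | step 12 | [5,8-bis(methoxymethoxy)-2,2-dimethyl-2H-chromen-6-yl]boronic acid | OB(O)c1cc(OCOC)c2OC(C)(C)C=Cc2c1OCOC
F2 | step 12 | allyl 2,4,6-trihydroxybenzoate | C=CCOC(=O)c1c(O)cc(O)cc1O
F3 | step 12 | allyl 2-hydroxy-4,6-bis(tert-butyldimethylsilyloxy)benzoate | C=CCOC(=O)c1c(O)cc(O[Si](C)(C)C(C)(C)C)cc1O[Si](C)(C)C(C)(C)C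
F4 | step 12 | allyl 2-{[5,8-bis(methoxymethoxy)-2,2-dimethyl-2H-chromen-6-yl]oxy}-4,6-bis(tert-butyldimethylsilyloxy)benzoate | C=CCOC(=O)c1c(O[Si](C)(C)C(C)(C)C)cc(O[Si](C)(C)C(C)(C)C)cc1Oc1cc(OCOC)c2OC(C)(C)C=Cc2c1OCOC
F5 | step 12 | allyl 2-{[5,8-bis(methoxymethoxy)-2,2-dimethyl-2H-chromen-6-yl]oxy}-4,6-dihydroxybenzoate | C=CCOC(=O)c1c(O)cc(O)cc1Oc1cc(OCOC)c2OC(C)(C)C=Cc2c1OCOC
F6 | step 11 | allyl 3-bromopropiolate | C=CCOC(=O)C#CBr
F7 | step 11 | allyl 3-bromo-3-{[5,8-bis(methoxymethoxy)-2,2-dimethyl-2H-chromen-6-yl]oxy}acrylate (E/Z mixture) | C=CCOC(=O)C=C(Br)Oc1cc(OCOC)c2OC(C)(C)C=Cc2c1OCOC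
F8 | step 13 | allyl 2-{[5,8-bis(methoxymethoxy)-2,2-dimethyl-2H-chromen-6-yl]oxy}-4,6-bis(tert-butyldimethylsilyloxy)-3,5-diprenylbenzoate | C=CCOC(=O)c1c(O[Si](C)(C)C(C)(C)C)c(CC=C(C)C)c(O[Si](C)(C)C(C)(C)C)c(CC=C(C)C)c1Oc1cc(OCOC)c2OC(C)(C)C=Cc2c1OCOC
F9 | step 13 | allyl 2-[(5,8-dihydroxy-2,2-dimethyl-2H-chromen-6-yl)oxy]-4,6-bis(tert-butyldimethylsilyloxy)-3,5-diprenylbenzoate | C=CCOC(=O)c1c(O[Si](C)(C)C(C)(C)C)c(CC=C(C)C)c(O[Si](C)(C)C(C)(C)C)c(CC=C(C)C)c1Oc1cc(O)c2OC(C)(C)C=Cc2c1O
F10 | step 13 | 2-[(5,8-dihydroxy-2,2-dimethyl-2H-chromen-6-yl)oxy]-4,6-bis(tert-butyldimethylsilyloxy)-3,5-diprenylbenzoic acid | OC(=O)c1c(O[Si](C)(C)C(C)(C)C)c(CC=C(C)C)c(O[Si](C)(C)C(C)(C)C)c(CC=C(C)C)c1Oc1cc(O)c2OC(C)(C)C=Cc2c1O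
F11 | step 13 | garcinisidone E bis(tert-butyldimethylsilyl) ether | CC(C)=CCc1c(O[Si](C)(C)C(C)(C)C)c(CC=C(C)C)c2c(c1O[Si](C)(C)C(C)(C)C)C(=O)Oc1c(cc(O)c3c1C=CC(C)(C)O3)O2
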